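**Retrosynthetic overview**
1. Numbering used: ring A = C4–C5–C6–C7–C16, ring B = C1–C2–C3–C4–C16–C15 (C1=C15), ring C = the eleven-membered ring C1/C15/C16/C7–C14. Target 29 ← tetraol 28 (selective triacetylation) ← enone 27 (hydroxyl-directed reduction) ← silylene-bridged tetracycle 26.
2. Key disconnection: ring B of 26 ← two-carbon ring expansion of a cis-fused bicyclo[3.2.0]heptan-6-one (ring A plus a four-membered ring) by insertion of the propynyl group on C14 into the C2–C16 bond (new bonds C1–C2 and C15–C16). It is run transannularly inside the 14-membered silicon-bridged macrocycle 23, so ring C closes in the same operation.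
3. Enabling feature: ring B is a cyclohexene whose tetrasubstituted C1=C15 olefin sits next to oxygenated C2 (the retron of alkyne plus cyclobutanone), and C4–C16 is a cis ring fusion (the former cyclobutane bond). The C3 and C14 oxygens lie on the same face on either side of C2–C1, so an O3–Si–O14 tether can fix both the alkyne orientation and the C–C bond that breaks.
4. 23 ← Nozaki–Hiyama–Kishi closure of C8–C9 in silaketal 21 ← hydroxy cyclobutanone 13 + hydroxy ynal 19 (from (S)-citronellal: C12 from the pool, C14 by asymmetric transfer hydrogenation).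
5. 13 ← allenoate [2+2] on 1,4-dimethylcyclohexa-1,4-diene (from p-xylene), then ozonolysis/aldol remodelling of the six-membered ring into ring A. Ring order: four-membered ring → ring A → 14-membered macrocycle → rings B and C together.

Key step: step 17

Assumption: in the reagent-controlled step 15 the ligand enantiomer written is the one expected to give the drawn configuration; if the sense of induction proves opposite, its mirror image is used with no other change.

**Route**

Step 1
Reactants: 1 p-xylene
Product: 2 1,4-dimethylcyclohexa-1,4-diene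
Conditions: Li, NH3 (l), THF, EtOH, −78 → −33 °C
Reagents that add atoms: none
Why: Birch reduction of a 1,4-dialkylbenzene should leave both alkyl groups on the remaining double bonds, giving the skipped 1,4-diene.

Step 2
Reactants: 2 1,4-dimethylcyclohexa-1,4-diene; 3 ethyl buta-2,3-dienoate
Product: 4 ethyl (E)-2-(cis-1,4-dimethylbicyclo[4.2.0]oct-3-en-7-ylidene)acetate
Conditions: 2 (3 equiv), o-tolyl-CBS oxazaborolidine activated with AlBr3 (20 mol %; catalyst enantiomer chosen for the drawn configuration), CH2Cl2, −78 → −30 °C
Reagents that add atoms: none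
Why: In this Lewis-acid-catalysed enantioselective allenoate–alkene [2+2] cycloaddition the electrophilic central allene carbon should bond to the less substituted olefin carbon (future C16) and the CH2 terminus to the methyl-bearing carbon (future C4), suprafacially (cis fusion), and since the two olefins of 2 are homotopic the chiral Lewis acid only has to choose the olefin face, which sets C4 and C16.

Step 3
Reactants: 4 ethyl (E)-2-(cis-1,4-dimethylbicyclo[4.2.0]oct-3-en-7-ylidene)acetate
Product: 5 2-[cis-1-methyl-3-oxo-2-(2-oxopropyl)cyclobutyl]acetaldehyde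
Conditions: O3, CH2Cl2/MeOH, −78 °C; then Me2S, −78 °C → rt
Reagents that add atoms: ozone, [O-][O+]=O
Why: Exhaustive ozonolysis with reductive work-up should cleave both the ring olefin (to the acetonyl and formylmethyl arms) and the exocyclic enoate (to the cyclobutanone) without touching the two stereocentres.

Step 4
Reactants: 5 2-[cis-1-methyl-3-oxo-2-(2-oxopropyl)cyclobutyl]acetaldehyde
Product: 6 cis-4-acetyl-1-methylbicyclo[3.2.0]hept-3-en-6-one
Conditions: KOH (0.2 M aq.), THF, 0 °C → rt
Reagents that add atoms: none
Why: Base-mediated intramolecular aldol condensation should close ring A through the internal CH2 of the methyl ketone onto the neopentyl aldehyde (five-membered ring, then dehydration), and since only cis-disposed arms can close, any epimerisation at C16 converges on the cis-fused product.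

Step 5
Reactants: 6 cis-4-acetyl-1-methylbicyclo[3.2.0]hept-3-en-6-one
Product: 7 6,6-ethylenedioxy ketal of 6 (spiro-dioxolane at the cyclobutanone carbon)
Conditions: Me3SiOCH2CH2OSiMe3, Me3SiOTf (5 mol %), CH2Cl2, −78 °C
Reagents that add atoms: 1,2-bis(trimethylsilyloxy)ethane, C[Si](C)(C)OCCO[Si](C)(C)C
Why: Silyl-triflate-catalysed ketalisation should select the strained saturated cyclobutanone over the conjugated acetyl group.

Step 6
Reactants: 7 6,6-ethylenedioxy ketal of 6
Product: 8 4-endo-acetyl-6,6-ethylenedioxy-1-methylbicyclo[3.2.0]heptane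
Conditions: H2 (1 atm), Pd/C (10 wt %), EtOAc, rt
Reagents that add atoms: none
Why: Heterogeneous hydrogenation of the enone C=C should deliver hydrogen from the convex (exo) face of the cis-fused bicycle, placing the C7 hydrogen exo and the acetyl group endo, cis to the four-membered ring.

Step 7
Reactants: 8 4-endo-acetyl-6,6-ethylenedioxy-1-methylbicyclo[3.2.0]heptane
Product: 9 enol triflate of 8 (4-endo-[1-(trifluoromethylsulfonyloxy)ethenyl] ketal)
Conditions: KN(SiMe3)2, THF, −78 °C; then PhNTf2, −78 → 0 °C
Reagents that add atoms: N-phenylbis(trifluoromethanesulfonimide), O=S(=O)(N(c1ccccc1)S(=O)(=O)C(F)(F)F)C(F)(F)F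
Why: Kinetic deprotonation at the methyl group and O-triflation should give the terminal enol triflate and lock the contra-thermodynamic endo configuration at C7, which is no longer epimerisable.

Step 8
Reactants: 9 enol triflate of 8
Product: 10 4-endo-[1-(trifluoromethylsulfonyloxy)ethenyl]-1-methylbicyclo[3.2.0]heptan-6-one
Conditions: HCl (2 M aq.), THF, 40 °C
Reagents that add atoms: water, O
Why: Acid hydrolysis of the dioxolane should return the cyclobutanone while the acid-stable enol triflate survives.

Step 9
Reactants: 10 4-endo-[1-(trifluoromethylsulfonyloxy)ethenyl]-1-methylbicyclo[3.2.0]heptan-6-one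
Product: 13 (1S,4R,5R,7R)-7-hydroxy-1-methyl-4-[1-(trifluoromethylsulfonyloxy)ethenyl]bicyclo[3.2.0]heptan-6-one, via silyl enol ether 11 (not isolated), via trimethylsilyloxy ketone 12 (not isolated)
Conditions: Me3SiOTf, Et3N, CH2Cl2, 0 °C; then dimethyldioxirane (acetone solution), −78 °C; then aq. citric acid, THF, 0 °C
Reagents that add atoms: dimethyldioxirane, CC1(C)OO1
Why: In this Rubottom-type oxidation soft enolisation can only go toward the CH2 (C3), and the dioxirane, which avoids Baeyer–Villiger oxidation of the cyclobutanone, should attack the silyl enol ether from the exo face, giving the hydroxyl cis to the angular methyl.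

Step 10
Reactants: 14 (S)-citronellal; 15 1-propynylmagnesium bromide
Product: 16 (6S)-6,10-dimethylundec-9-en-2-yn-4-ol (mixture of C4 epimers)
Conditions: THF, −78 → 0 °C
Reagents that add atoms: none
Why: Grignard addition to the aldehyde needs no stereocontrol because the carbinol is oxidised in the next step.

Step 11
Reactants: 16 (6S)-6,10-dimethylundec-9-en-2-yn-4-ol
Product: 17 (6S)-6,10-dimethylundec-9-en-2-yn-4-one
Conditions: Dess–Martin periodinane, NaHCO3, CH2Cl2, 0 °C → rt
Reagents that add atoms: none
Why: Dess–Martin oxidation of the propargylic alcohol should give the ynone without touching the remote methyl stereocentre.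

Step 12
Reactants: 17 (6S)-6,10-dimethylundec-9-en-2-yn-4-one
Product: 18 (4S,6S)-6,10-dimethylundec-9-en-2-yn-4-ol
Conditions: RuCl[(S,S)-TsDPEN](p-cymene) (1 mol %), i-PrOH, rt
Reagents that add atoms: none
Why: Noyori asymmetric transfer hydrogenation of an alkynyl ketone is catalyst-controlled, and the (S,S) catalyst should give the (S)-propargylic alcohol (future C14).

Step 13
Reactants: 18 (4S,6S)-6,10-dimethylundec-9-en-2-yn-4-ol
Product: 19 (4S,6S)-6-hydroxy-4-methylnon-7-ynal
Conditions: O3 (1 equiv), CH2Cl2/MeOH, −78 °C; then Me2S
Reagents that add atoms: ozone, [O-][O+]=O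
Why: Ozonolysis should be chemoselective because the electron-rich trisubstituted olefin reacts far faster than the internal alkyne, unmasking the C9 aldehyde.

Step 14
Reactants: 13 hydroxy cyclobutanone; 19 (4S,6S)-6-hydroxy-4-methylnon-7-ynal
Product: 21 diisopropylsilylene-linked bis-ether (silaketal) of 13 and 19, via chlorosilyl ether 20 (not isolated)
Conditions: i-Pr2SiCl2 (3 equiv), imidazole, CH2Cl2, 0 °C; removal of excess silane in vacuo; then 19, imidazole, DMF, 0 °C → rt
Reagents that add atoms: dichlorodiisopropylsilane, CC(C)[Si](Cl)(Cl)C(C)C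
Why: Sequential silylation (hindered alcohol first with excess dichlorosilane, then the unhindered propargylic alcohol) is the standard way to an unsymmetrical silicon tether and affects no stereocentre.

Step 15
Reactants: 21 silaketal
Product: 22 14-membered macrocyclic allylic alcohol ((9R)-hydroxy, 8(19)-methylene, silicon bridge O3–Si–O14, cyclobutanone and propynyl group intact)
Conditions: CrCl2 (8 equiv), NiCl2 (0.4 equiv), (S)-N-[2-(4-isopropyl-4,5-dihydrooxazol-2-yl)-6-methylphenyl]methanesulfonamide (8.5 equiv), Et3N (8.5 equiv), THF/MeCN, rt, slow addition of 21 (final 2 mM)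
Reagents that add atoms: none
Why: In this Nozaki–Hiyama–Kishi macrocyclisation the alkenylchromium species formed from the enol triflate should add only to the aldehyde (ketone and alkyne are inert), closing the unstrained 14-membered ring, with the chiral sulfonamide ligand on chromium controlling the face of addition at C9 (reagent control).

Step 16
Reactants: 22 macrocyclic allylic alcohol
Product: 23 tert-butyldimethylsilyl ether of 22
Conditions: t-BuMe2SiOTf, 2,6-lutidine, CH2Cl2, −40 → 0 °C
Reagents that add atoms: tert-butyldimethylsilyl triflate, CC(C)(C)[Si](C)(C)OS(=O)(=O)C(F)(F)F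
Why: Silylation masks the allylic hydroxyl, which could otherwise protonate organonickel intermediates, as an ether that zerovalent nickel does not ionise.

Step 17
Reactants: 23 macrocyclic silyl ether
Product: 26 tetracyclic enone (rings A, B and C formed; C2 ketone; O3–Si(i-Pr)2–O14 bridge; 9-O-silyl ether), via oxanickelacyclopentene 24 (not isolated), via nickelacycloheptenone 25 (not isolated)
Conditions: Ni(cod)2 (20 mol %), PCy3 (40 mol %), toluene (5 mM), 90 °C
Reagents that add atoms: none
Why: Proposed new method: zerovalent nickel should join the cyclobutanone C=O and the tethered alkyne by oxidative cyclisation (C1–C2 bond, 24), strain-driven β-carbon elimination should then move C16 from C2 to nickel (25), and C(sp2)–C(sp3) reductive elimination should form C15–C16; the closest known reaction type is the nickel-catalysed intermolecular insertion of alkynes into 3-substituted cyclobutanones (formal [4+2]) and its intramolecular alkene version, which has not been shown for a tethered alkyne or for cleavage of an acyl–C(methine) bond. Ring B closes as a two-carbon ring expansion of the four-membered ring (six-membered, both alkyne carbons endocyclic), ring C (eleven-membered) closes transannularly in the reductive elimination by contraction of the 14-membered ring, and a temporary seven-membered dioxasilepane closes in the oxidative cyclisation. No stereocentre is created: C16 keeps its configuration because β-carbon elimination and reductive elimination both go with retention at carbon, and the cis fusion and endo C7 substituent set in steps 2 and 6 are carried through. The step needs C2 to bond to C1 and not C15, and C2–C16 to break and not C2–C3; the silicon tether should secure both, because C2–C15 bonding would put an E-olefin into an eight-membered ring and migration of C3 could only end in an E-olefin within a seven-membered ring, whereas the wanted path keeps the olefin exocyclic to the siloxane ring. β-Hydride elimination from 25 should be shut off because C4 is quaternary and the only β-hydrogen (on C7) is anti to nickel, and the 1,1-disubstituted olefin and silyl ethers are far poorer partners for zerovalent nickel than the alkyne.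

Step 18
Reactants: 26 tetracyclic enone
Product: 27 triol enone (target skeleton with C2 ketone and free hydroxyls at C3, C9 and C14)
Conditions: HF·pyridine, pyridine/THF, 0 °C → rt
Reagents that add atoms: none
Why: Fluoride-mediated desilylation should remove the silicon bridge and the silyl ether together under non-basic conditions, releasing the strain of the bridged siloxane and leaving the α-hydroxy enone unepimerised.

Step 19
Reactants: 27 triol enone
Product: 28 tetraol (2,3-trans-diol; hydroxyls at C2, C3, C9 and C14)
Conditions: Me4NBH(OAc)3, MeCN/AcOH (1:1), −30 → 0 °C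
Reagents that add atoms: none
Why: In this hydroxyl-directed (Evans–Saksena-type) reduction the borohydride bound to the C3 and C14 hydroxyls, which both lie on the face opposite to the ring C bridge, should deliver hydride intramolecularly to that face of the C2 carbonyl, placing the new hydroxyl trans to the C3 hydroxyl with no conjugate reduction.

Step 20
Reactants: 28 tetraol
Product: 29 target triacetate (acetates at C2, C9 and C14, free C3 hydroxyl)
Conditions: Ac2O (3.3 equiv), pyridine, 4-(dimethylamino)pyridine (5 mol %), CH2Cl2, 0 °C
Reagents that add atoms: acetic anhydride, CC(=O)OC(C)=O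
Why: Acylation should take the three allylic secondary hydroxyls and leave the neopentyl C3 hydroxyl, which is flanked by the quaternary C4 and cis to its methyl group, free under these mild conditions.

**Compound list**
1 | p-xylene | Cc1ccc(C)cc1 | starting material
2 | 1,4-dimethylcyclohexa-1,4-diene | CC1=CCC(C)=CC1 | intermediate
3 | ethyl buta-2,3-dienoate | C=C=CC(=O)OCC | starting material
4 | ethyl (E)-2-(cis-1,4-dimethylbicyclo[4.2.0]oct-3-en-7-ylidene)acetate, ester syn to the ring CH2 | CCOC(=O)/C=C1\C[C@@]2(C)CC=C(C)C[C@@H]12 | intermediate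
5 | 2-[cis-1-methyl-3-oxo-2-(2-oxopropyl)cyclobutyl]acetaldehyde | CC(=O)C[C@H]1C(=O)C[C@@]1(C)CC=O | intermediate
6 | cis-4-acetyl-1-methylbicyclo[3.2.0]hept-3-en-6-one | CC(=O)C1=CC[C@]2(C)CC(=O)[C@H]12 | intermediate
7 | 6,6-ethylenedioxy ketal of 6 | CC(=O)C1=CC[C@]2(C)CC3(OCCO3)[C@H]12 | intermediate
8 | 4-endo-acetyl-6,6-ethylenedioxy-1-methylbicyclo[3.2.0]heptane | CC(=O)[C@@H]1CC[C@]2(C)CC3(OCCO3)[C@H]12 | intermediate
9 | enol triflate of 8 | C=C(OS(=O)(=O)C(F)(F)F)[C@@H]1CC[C@]2(C)CC3(OCCO3)[C@H]12 | intermediate
10 | 4-endo-[1-(trifluoromethylsulfonyloxy)ethenyl]-1-methylbicyclo[3.2.0]heptan-6-one | C=C(OS(=O)(=O)C(F)(F)F)[C@@H]1CC[C@]2(C)CC(=O)[C@H]12 | intermediate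
11 | trimethylsilyl enol ether of 10 (bicyclo[3.2.0]hept-6-ene) | C=C(OS(=O)(=O)C(F)(F)F)[C@@H]1CC[C@]2(C)C=C(O[Si](C)(C)C)[C@H]12 | intermediate
12 | 7-exo-trimethylsilyloxy derivative of 10 | C=C(OS(=O)(=O)C(F)(F)F)[C@@H]1CC[C@]2(C)[C@@H](O[Si](C)(C)C)C(=O)[C@H]12 | intermediate
13 | (1S,4R,5R,7R)-7-hydroxy-1-methyl-4-[1-(trifluoromethylsulfonyloxy)ethenyl]bicyclo[3.2.0]heptan-6-one (hydroxyl exo, cis to methyl; side chain endo) | C=C(OS(=O)(=O)C(F)(F)F)[C@@H]1CC[C@]2(C)[C@@H](O)C(=O)[C@H]12 | intermediate
14 | (S)-citronellal | O=CC[C@@H](C)CCC=C(C)C | starting material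
15 | 1-propynylmagnesium bromide | CC#C[Mg]Br | starting material
16 | (6S)-6,10-dimethylundec-9-en-2-yn-4-ol, C4 epimers | CC#CC(O)C[C@@H](C)CCC=C(C)C | intermediate
17 | (6S)-6,10-dimethylundec-9-en-2-yn-4-one | CC#CC(=O)C[C@@H](C)CCC=C(C)C | intermediate
18 | (4S,6S)-6,10-dimethylundec-9-en-2-yn-4-ol | CC#C[C@@H](O)C[C@@H](C)CCC=C(C)C | intermediate
19 | (4S,6S)-6-hydroxy-4-methylnon-7-ynal | CC#C[C@@H](O)C[C@@H](C)CCC=O | intermediate
20 | chlorodiisopropylsilyl ether of 13 | C=C(OS(=O)(=O)C(F)(F)F)[C@@H]1CC[C@]2(C)[C@@H](O[Si](Cl)(C(C)C)C(C)C)C(=O)[C@H]12 | intermediate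
21 | diisopropylsilylene bis-ether of 13 (O3) and 19 (O14) | C=C(OS(=O)(=O)C(F)(F)F)[C@@H]1CC[C@]2(C)[C@@H](O[Si](C(C)C)(C(C)C)O[C@H](C#CC)C[C@@H](C)CCC=O)C(=O)[C@H]12 | intermediate
22 | 14-membered macrocyclic (9R)-allylic alcohol with 8(19)-methylene, cyclobutanone and C14 propynyl group | C=C1[C@H](O)CC[C@H](C)C[C@@H](C#CC)O[Si](C(C)C)(C(C)C)O[C@H]2C(=O)[C@@H]3[C@H]1CC[C@@]32C | intermediate
23 | 9-O-tert-butyldimethylsilyl ether of 22 | C=C1[C@H](O[Si](C)(C)C(C)(C)C)CC[C@H](C)C[C@@H](C#CC)O[Si](C(C)C)(C(C)C)O[C@H]2C(=O)[C@@H]3[C@H]1CC[C@@]32C | intermediate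
24 | oxanickelacyclopentene from 23 (C1–C2 bond formed; phosphine ligands on nickel omitted) | C=C1[C@H](O[Si](C)(C)C(C)(C)C)CC[C@H](C)C[C@@H]4O[Si](C(C)C)(C(C)C)O[C@H]2[C@]5(O[Ni]C(C)=C45)[C@@H]3[C@H]1CC[C@@]32C | intermediate
25 | seven-membered nickelacycle (nickel on C15 and C16, C2 ketone; ligands omitted) | C=C1[C@H](O[Si](C)(C)C(C)(C)C)CC[C@H](C)C[C@@H]4O[Si](C(C)C)(C(C)C)O[C@H]2C(=O)C4=C(C)[Ni][C@@H]3[C@H]1CC[C@@]32C | intermediate
26 | tetracyclic enone: target skeleton with C2 ketone, O3–Si(i-Pr)2–O14 bridge and 9-O-silyl ether | C=C1[C@H](O[Si](C)(C)C(C)(C)C)CC[C@H](C)C[C@H](O[Si](C(C)C)(C(C)C)O4)C2=C(C)[C@@H]3[C@H]1CC[C@]3(C)[C@@H]4C2=O | intermediate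
27 | triol enone: target skeleton with C2 ketone and free C3, C9, C14 hydroxyls | C=C1[C@H](O)CC[C@H](C)C[C@H](O)C2=C(C)[C@@H]3[C@H]1CC[C@]3(C)[C@@H](O)C2=O | intermediate
28 | tetraol: target skeleton with free C2, C3, C9, C14 hydroxyls (2,3-trans) | C=C1[C@H](O)CC[C@H](C)C[C@H](O)C2=C(C)[C@@H]3[C@H]1CC[C@]3(C)[C@@H](O)[C@@H]2O | intermediate
29 | target triacetate (CNP0318778.1) | C=C1[C@H](OC(C)=O)CC[C@H](C)C[C@H](OC(C)=O)C2=C(C)[C@@H]3[C@H]1CC[C@]3(C)[C@@H](O)[C@@H]2OC(C)=O | target

**Totals**
Total step count: 20. Longest linear sequence: 16 steps (steps 1–9, then 14–20); steps 10–13 form the convergent branch to 19.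

**Steps most likely to fail**

1. Step 17. What may go wrong: β-carbon elimination may take the C2–C3 bond, the oxidative cyclisation may stall because the macrocycle cannot bring alkyne and carbonyl together, or strain may build up in the bridged siloxane before reductive elimination. The fallback uses known reaction types and sets out from 23. A low-valent titanium alkyne complex (Ti(OiPr)4 and 2 i-PrMgCl premixed at −78 °C, then 23, −50 °C) should add transannularly to the cyclobutanone carbonyl through the same seven-membered closure; iodinolysis (I2) of the oxatitanacycle gives the (Z)-β-iodoalkenyl cyclobutanol F1. Palladium-catalysed ring-opening coupling of this tertiary cyclobutanol with its own alkenyl iodide (Pd(PPh3)4, Cs2CO3, toluene, 80 °C; oxidative addition, palladium alkoxide, β-carbon elimination, C–C reductive elimination) then returns to the route at 26.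

2. Step 15. What may go wrong: poor facial selectivity at C9 during ring closure, or intermolecular coupling competing with cyclisation. Oxidation and reagent-controlled reduction is not available here because the cyclobutanone would also be reduced. The fallback sets out from 21: the coupling is run without relying on the ligand, the epimers are separated, and the unwanted (9S)-alcohol F2 is inverted by Mitsunobu reaction (ClCH2CO2H, PPh3, DIAD, THF) to the (9R)-chloroacetate F3. Mild cleavage (thiourea, NaHCO3, EtOH/THF) returns to the route at 22.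

3. Step 2. What may go wrong: low enantiofacial discrimination, or hydride transfer and ene reaction of the skipped diene under the strong Lewis acid. The fallback replaces catalyst control by auxiliary control and sets out from 2. Buta-2,3-dienoic acid is esterified with 8-phenylmenthol (enantiomer as required for 5; DCC, DMAP) to 8-phenylmenthyl buta-2,3-dienoate F4. The EtAlCl2-promoted [2+2] cycloaddition with 2 gives the 8-phenylmenthyl ester analogue of 4, F5, whose diastereomers are separated. Ozonolysis under the conditions of step 3 removes the auxiliary as its glyoxylate and returns to the route at 5.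

**Further compounds**
F1 | step 17 | (Z)-β-iodoalkenyl cyclobutanol (C1–C2 bond formed, iodine on C15, tertiary hydroxyl on C2) | C=C1[C@H](O[Si](C)(C)C(C)(C)C)CC[C@H](C)C[C@@H]4O[Si](C(C)C)(C(C)C)O[C@H]2[C@@](O)(/C4=C(/C)I)[C@@H]3[C@H]1CC[C@@]32C
F2 | step 15 | (9S)-epimer of 22 | C=C1[C@@H](O)CC[C@H](C)C[C@@H](C#CC)O[Si](C(C)C)(C(C)C)O[C@H]2C(=O)[C@@H]3[C@H]1CC[C@@]32C
F3 | step 15 | (9R)-chloroacetate of 22 | C=C1[C@H](OC(=O)CCl)CC[C@H](C)C[C@@H](C#CC)O[Si](C(C)C)(C(C)C)O[C@H]2C(=O)[C@@H]3[C@H]1CC[C@@]32C
F4 | step 2 | 8-phenylmenthyl buta-2,3-dienoate (one enantiomer; the SMILES of F4 and F5 omit the stereocentres of the auxiliary) | CC(C)(c1ccccc1)C1CCC(C)CC1OC(=O)C=C=C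
F5 | step 2 | 8-phenylmenthyl ester analogue of 4 | CC(C)(c1ccccc1)C1CCC(C)CC1OC(=O)/C=C2\C[C@@]3(C)CC=C(C)C[C@@H]23
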